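**Retrosynthetic overview**
1. Target ⇐ 15‑O‑silyl removal and HWE olefination (glycolaldehyde) of an 8‑O‑(2‑phosphonopropanoyl) ester.
2. Ten‑membered (Z,E)‑cyclodecadiene ⇐ Ramberg–Bäcklund ring contraction of an eleven‑membered α‑chlorosulfone (S between C1 and C10); this creates the ring‑cis C1=C10 alkene.
3. Thiacycle ⇐ intramolecular S‑alkylation of a C10 thiol (from AcSH conjugate addition to a crotonyl ketone) with the C1 chloride; C8 from CBS reduction.
4. trans,trans‑γ‑Lactone ⇐ syn‑selective boron aldol/lactonisation of a chiral‑pool γ‑keto ester (C11) with a (Z)‑γ‑silyloxy enal (C4=C5 set by anti‑carbomagnesiation of propargyl alcohol).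
5. Ring order: γ‑lactone → 11‑membered thiacycle → 10‑membered carbocycle.

Assumption: the target SMILES is read as C1=C10 ring‑cis, C4=C5 ring‑trans, 6R,7R,8S,11S; late intermediates are named with germacrane numbering (ring C1–C10; C11/C12/C13 = lactone CH/C=O/CH3 on C7; C14 = CH3 on C10; C15 = CH2O on C4).

**Step 1**
Reactants: 1 prop‑2‑yn‑1‑ol + 2 1‑bromo‑3‑chloropropane
Product: 5 (Z)-2-(3-chloropropyl)-3-iodoprop-2-en-1-ol, via Grignard reagent 3 (not isolated), via alkenylmagnesium alkoxide 4 (not isolated)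
Conditions: 2, Mg, THF, 0–10 °C (3 equiv of 3); then 1, CuI (10 mol %), THF, 0 °C → rt; then I2, THF, −20 °C
Reagents that add atoms: iodine (II)
Why: Cu‑catalysed anti‑carbomagnesiation of the propargylic alkoxide (Duboudin type) places the alkyl group on C4 and Mg on C5 cis to CH2O in a chelate, so iodinolysis with retention fixes the ring‑trans C4=C5 geometry; Mg inserts into C–Br and leaves C–Cl.

**Step 2**
Reactants: 5 (Z)-2-(3-chloropropyl)-3-iodoprop-2-en-1-ol
Product: 6 tert-butyl{[(Z)-2-(3-chloropropyl)-3-iodoprop-2-en-1-yl]oxy}dimethylsilane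
Conditions: TBSCl, imidazole, DMF, 0 °C → rt
Reagents that add atoms: tert‑butyldimethylsilyl chloride (CC(C)(C)[Si](C)(C)Cl)
Why: Standard silylation of the primary allylic alcohol (C15–O), needed because every later C–O acylation must be selective for C8.

**Step 3**
Reactants: 6 tert-butyl{[(Z)-2-(3-chloropropyl)-3-iodoprop-2-en-1-yl]oxy}dimethylsilane
Product: 8 (Z)-4-{[tert-butyl(dimethyl)silyl]oxy}-3-(3-chloropropyl)but-2-enal, via vinyllithium 7 (not isolated)
Conditions: t‑BuLi (2.1 equiv), Et2O, −78 °C; DMF, −78 → −20 °C; aq. NH4Cl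
Reagents that add atoms: N,N‑dimethylformamide (CN(C)C=O)
Why: Iodine–lithium exchange with retention of alkene geometry is much faster than any reaction of the primary chloride at −78 °C, and formylation gives the C6 aldehyde.

**Step 4**
Reactants: 9 methyl (R)-3-bromo-2-methylpropanoate + 10 (E)-but-2-enoyl chloride
Product: 12 methyl (2S,5E)-2-methyl-4-oxohept-5-enoate, via organozinc bromide 11 (not isolated)
Conditions: Zn dust (TMSCl/BrCH2CH2Br‑activated), LiCl, THF, 40 °C; then 10, Pd(PPh3)4 (3 mol %), THF, 0 °C → rt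
Reagents that add atoms: none
Why: The zinc homoenolate is configurationally stable at the ester α‑carbon (C11, chiral pool), and its Pd‑catalysed Negishi‑type acylation forms C7–C8 without 1,4‑addition.

**Step 5**
Reactants: 12 methyl (2S,5E)-2-methyl-4-oxohept-5-enoate + 8 (Z)-4-{[tert-butyl(dimethyl)silyl]oxy}-3-(3-chloropropyl)but-2-enal
Product: 16 (3S,4S,5R)-4-[(2E)-but-2-enoyl]-5-[(1Z)-2-({[tert-butyl(dimethyl)silyl]oxy}methyl)-5-chloropent-1-en-1-yl]-3-methyloxolan-2-one, via boron enolate 13 (not isolated), via boron aldolate 14 (not isolated), via hydroxy ester 15 (not isolated)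
Conditions: (−)-Ipc2BOTf, i‑Pr2NEt, CH2Cl2, −78 °C; 8, −78 → −20 °C; H2O2, pH 7 buffer, MeOH, 0 °C; then PPTS (cat.), CH2Cl2, rt
Reagents that add atoms: none
Why: Paterson Ipc‑boron aldol: the (Z)‑enolborinate reacts through a chair transition state to give the 6,7‑syn adduct with reagent‑controlled Si‑face attack on the enal (C6 R; C7 as in the target), and the γ‑hydroxy ester then closes to the trans,trans γ‑lactone; because C11 is already fixed, the minor facial isomer is a separable diastereomer.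

**Step 6**
Reactants: 16 (3S,4S,5R)-4-[(2E)-but-2-enoyl]-5-[(1Z)-2-({[tert-butyl(dimethyl)silyl]oxy}methyl)-5-chloropent-1-en-1-yl]-3-methyloxolan-2-one
Product: 17 S-{(2RS)-4-[(2R,3S,4S)-2-[(1Z)-2-({[tert-butyl(dimethyl)silyl]oxy}methyl)-5-chloropent-1-en-1-yl]-4-methyl-5-oxooxolan-3-yl]-4-oxobutan-2-yl} ethanethioate
Conditions: AcSH (3 equiv), CH2Cl2, rt, no base
Reagents that add atoms: thioacetic acid (CC(=O)S)
Why: Uncatalysed thia‑Michael addition of the thioacid puts sulfur on C10 under acidic conditions that cannot trigger E1cB opening of the β‑acyloxy ketone; the C10 mixture is irrelevant because C10 becomes sp2.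

**Step 7**
Reactants: 17 (thioacetate ketone)
Product: 18 S-{(2RS,4S)-4-[(2R,3R,4S)-2-[(1Z)-2-({[tert-butyl(dimethyl)silyl]oxy}methyl)-5-chloropent-1-en-1-yl]-4-methyl-5-oxooxolan-3-yl]-4-hydroxybutan-2-yl} ethanethioate
Conditions: (R)-Me‑CBS (0.5 equiv), BH3·SMe2 (1.1 equiv), THF, −30 °C; MeOH
Reagents that add atoms: none
Why: Corey–Bakshi–Shibata reduction: with the α‑branched C7 as large and C9H2 as small substituent, the (R)‑oxazaborolidine delivers hydride to give the 8S carbinol.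

**Step 8**
Reactants: 18 (C8 alcohol)
Product: 19 (1S,3RS)-3-(acetylsulfanyl)-1-[(2R,3R,4S)-2-[(1Z)-2-({[tert-butyl(dimethyl)silyl]oxy}methyl)-5-chloropent-1-en-1-yl]-4-methyl-5-oxooxolan-3-yl]butyl 2-(diethoxyphosphoryl)propanoate
Conditions: 2‑(diethoxyphosphoryl)propanoic acid, DCC, DMAP (5 mol %), CH2Cl2, 0 °C
Reagents that add atoms: 2‑(diethoxyphosphoryl)propanoic acid (CCOP(=O)(OCC)C(C)C(=O)O)
Why: Steglich esterification acylates the only free hydroxyl (C8) with the HWE handle, which also removes the risk of 6,12 → 8,12 translactonisation in the basic steps that follow.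

**Step 9**
Reactants: 19 (thioacetate phosphonoester)
Product: 21 15-O-TBS-8-O-[2-(diethoxyphosphoryl)propanoyl]-1,10-seco-1,10-epithiogermacr-4-en-12,6-olide (11-membered thiacycle; 6R,7R,8S,11S; C4=C5 ring-trans; C10 epimers), via thiol 20 (not isolated)
Conditions: N2H4·AcOH, DMF, rt, 30 min; then syringe‑pump addition to Cs2CO3, NaI (cat.), degassed DMF (2 mM), 45 °C
Reagents that add atoms: none
Why: Hydrazinolysis cleaves the thioester selectively over the O‑esters, and caesium‑thiolate SN2 displacement of the (iodide‑exchanged) primary chloride under high dilution closes the eleven‑membered sulfide.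

**Step 10**
Reactants: 21 (thiacycle)
Product: 23 1-chloro-15-O-TBS-8-O-[2-(diethoxyphosphoryl)propanoyl]-1,10-seco-1,10-episulfonylgermacr-4-en-12,6-olide (cyclic α-chlorosulfone; diastereomer mixture), via α-chloro sulfide 22 (not isolated)
Conditions: NCS, CCl4, 0 °C → rt; then mCPBA (2.5 equiv), NaHCO3, CH2Cl2, −20 → 0 °C
Reagents that add atoms: N‑chlorosuccinimide (O=C1CCC(=O)N1Cl); 3‑chloroperoxybenzoic acid (OOC(=O)c1cccc(Cl)c1)
Why: Pummerer‑type α‑chlorination of the sulfide followed by peracid oxidation (sulfur reacts faster than the C4=C5 alkene, which is deactivated by two allylic oxygens) gives the Ramberg–Bäcklund precursor; chlorination at C10 instead of C1 would lead to the same alkene.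

**Step 11**
Reactants: 23 (cyclic α‑chlorosulfone) + 24 glycolaldehyde dimer (1,4‑dioxane‑2,5‑diol)
Product: 27 (3S,3aR,4S,6Z,10Z,11aR)-10-({[tert-butyl(dimethyl)silyl]oxy}methyl)-3,6-dimethyl-2-oxo-2,3,3a,4,5,8,9,11a-octahydrocyclodeca[b]furan-4-yl (2E)-4-hydroxy-2-methylbut-2-enoate, via episulfone 25 (not isolated), via ring-contracted phosphonate 26 (not isolated)
Conditions: KOt‑Bu (6 equiv), THF/t‑BuOH, −40 → 0 °C; then CF3CH2OH (6 equiv), 24 (1.5 equiv), 0 °C → rt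
Reagents that add atoms: none
Why: Proposed new method: a Ramberg–Bäcklund ring contraction run on a transient polyanion and coupled in the same flask to a pKa‑gated HWE olefination — KOt‑Bu first deprotonates the phosphonoacetate (pKa ≈ 19) and the lactone (pKa ≈ 25), masking both carbonyls as non‑electrophilic carbanions, then the α′‑sulfonyl C–H; ionic 1,3‑displacement of chloride gives the cis‑fused episulfone 25 (the trans‑fused one would place a second E‑alkene in the ten‑ring and is several kcal/mol higher), which loses SO2 stepwise to the (Z)‑C1=C10 alkene and so contracts the 11‑membered thiacycle to the cyclodecadiene; CF3CH2OH (pKa ≈ 23.5) then reprotonates the lactone enolate (to the more stable 11S epimer, methyl trans to C8) but not the phosphonate carbanion, which olefinates glycolaldehyde E‑selectively; the closest known reactions are KOt‑Bu Ramberg–Bäcklund ring contractions of cyclic α‑chlorosulfones to medium rings and HWE reactions of 2‑phosphonopropionates with potassium alkoxides.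

**Step 12**
Reactants: 27 (15‑O‑TBS ether of the target)
Product: 28 (3S,3aR,4S,6Z,10Z,11aR)-10-(hydroxymethyl)-3,6-dimethyl-2-oxo-2,3,3a,4,5,8,9,11a-octahydrocyclodeca[b]furan-4-yl (2E)-4-hydroxy-2-methylbut-2-enoate
Conditions: HF·pyridine, pyridine, THF, 0 °C
Reagents that add atoms: none
Why: Buffered fluoride cleaves the primary allylic silyl ether and leaves both esters and the acid‑sensitive 1,5‑diene intact.

**Compound list**
1 | prop-2-yn-1-ol | C#CCO | starting material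
2 | 1-bromo-3-chloropropane | ClCCCBr | starting material
3 | (3-chloropropyl)magnesium bromide | ClCCC[Mg]Br | intermediate
4 | bromomagnesium (Z)-3-(bromomagnesio)-2-(3-chloropropyl)prop-2-en-1-olate | ClCCC/C(CO[Mg]Br)=C/[Mg]Br | intermediate
5 | (Z)-2-(3-chloropropyl)-3-iodoprop-2-en-1-ol | ClCCC/C(CO)=C/I | intermediate
6 | tert-butyl{[(Z)-2-(3-chloropropyl)-3-iodoprop-2-en-1-yl]oxy}dimethylsilane | ClCCC/C(CO[Si](C)(C)C(C)(C)C)=C/I | intermediate
7 | [(Z)-3-{[tert-butyl(dimethyl)silyl]oxy}-2-(3-chloropropyl)prop-1-en-1-yl]lithium | ClCCC/C(CO[Si](C)(C)C(C)(C)C)=C/[Li] | intermediate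
8 | (Z)-4-{[tert-butyl(dimethyl)silyl]oxy}-3-(3-chloropropyl)but-2-enal | ClCCC/C(CO[Si](C)(C)C(C)(C)C)=C/C=O | intermediate
9 | methyl (R)-3-bromo-2-methylpropanoate | COC(=O)[C@@H](C)CBr | starting material
10 | (E)-but-2-enoyl chloride | C/C=C/C(Cl)=O | starting material
11 | [(R)-3-methoxy-2-methyl-3-oxopropyl]zinc bromide | COC(=O)[C@@H](C)C[Zn]Br | intermediate
12 | methyl (2S,5E)-2-methyl-4-oxohept-5-enoate | COC(=O)[C@@H](C)CC(=O)/C=C/C | intermediate
13 | methyl (2S,3Z,5E)-4-{[bis(isopinocampheyl)boranyl]oxy}-2-methylhepta-3,5-dienoate | COC(=O)[C@@H](C)/C=C(\OB([C@@H]1C[C@@H]2C[C@H]([C@H]1C)C2(C)C)[C@@H]1C[C@@H]2C[C@H]([C@H]1C)C2(C)C)/C=C/C | intermediate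
14 | O-bis(isopinocampheyl)boranyl aldolate of 15 | ClCCC/C(CO[Si](C)(C)C(C)(C)C)=C/[C@@H](OB([C@@H]1C[C@@H]2C[C@H]([C@H]1C)C2(C)C)[C@@H]1C[C@@H]2C[C@H]([C@H]1C)C2(C)C)[C@@H](C(=O)/C=C/C)[C@H](C)C(=O)OC | intermediate
15 | methyl (2S,3S,5E)-3-[(1R,2Z)-3-({[tert-butyl(dimethyl)silyl]oxy}methyl)-6-chloro-1-hydroxyhex-2-en-1-yl]-2-methyl-4-oxohept-5-enoate | ClCCC/C(CO[Si](C)(C)C(C)(C)C)=C/[C@@H](O)[C@@H](C(=O)/C=C/C)[C@H](C)C(=O)OC | intermediate
16 | (3S,4S,5R)-4-[(2E)-but-2-enoyl]-5-[(1Z)-2-({[tert-butyl(dimethyl)silyl]oxy}methyl)-5-chloropent-1-en-1-yl]-3-methyloxolan-2-one | ClCCC/C(CO[Si](C)(C)C(C)(C)C)=C/[C@H]1OC(=O)[C@@H](C)[C@@H]1C(=O)/C=C/C | intermediate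
17 | S-{(2RS)-4-[(2R,3S,4S)-2-[(1Z)-2-({[tert-butyl(dimethyl)silyl]oxy}methyl)-5-chloropent-1-en-1-yl]-4-methyl-5-oxooxolan-3-yl]-4-oxobutan-2-yl} ethanethioate | ClCCC/C(CO[Si](C)(C)C(C)(C)C)=C/[C@H]1OC(=O)[C@@H](C)[C@@H]1C(=O)CC(C)SC(C)=O | intermediate
18 | S-{(2RS,4S)-4-[(2R,3R,4S)-2-[(1Z)-2-({[tert-butyl(dimethyl)silyl]oxy}methyl)-5-chloropent-1-en-1-yl]-4-methyl-5-oxooxolan-3-yl]-4-hydroxybutan-2-yl} ethanethioate | ClCCC/C(CO[Si](C)(C)C(C)(C)C)=C/[C@H]1OC(=O)[C@@H](C)[C@@H]1[C@@H](O)CC(C)SC(C)=O | intermediate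
19 | (1S,3RS)-3-(acetylsulfanyl)-1-[(2R,3R,4S)-2-[(1Z)-2-({[tert-butyl(dimethyl)silyl]oxy}methyl)-5-chloropent-1-en-1-yl]-4-methyl-5-oxooxolan-3-yl]butyl 2-(diethoxyphosphoryl)propanoate | ClCCC/C(CO[Si](C)(C)C(C)(C)C)=C/[C@H]1OC(=O)[C@@H](C)[C@@H]1[C@@H](OC(=O)C(C)P(=O)(OCC)OCC)CC(C)SC(C)=O | intermediate
20 | (1S,3RS)-1-[(2R,3R,4S)-2-[(1Z)-2-({[tert-butyl(dimethyl)silyl]oxy}methyl)-5-chloropent-1-en-1-yl]-4-methyl-5-oxooxolan-3-yl]-3-sulfanylbutyl 2-(diethoxyphosphoryl)propanoate | ClCCC/C(CO[Si](C)(C)C(C)(C)C)=C/[C@H]1OC(=O)[C@@H](C)[C@@H]1[C@@H](OC(=O)C(C)P(=O)(OCC)OCC)CC(C)S | intermediate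
21 | 15-O-TBS-8-O-[2-(diethoxyphosphoryl)propanoyl]-1,10-seco-1,10-epithiogermacr-4-en-12,6-olide (S bridges C1 and C10; 6R,7R,8S,11S; C10 epimers) | CC1SCCC/C(CO[Si](C)(C)C(C)(C)C)=C/[C@H]2OC(=O)[C@@H](C)[C@@H]2[C@@H](OC(=O)C(C)P(=O)(OCC)OCC)C1 | intermediate
22 | 1-chloro derivative of 21 (α-chloro sulfide) | CC1SC(Cl)CC/C(CO[Si](C)(C)C(C)(C)C)=C/[C@H]2OC(=O)[C@@H](C)[C@@H]2[C@@H](OC(=O)C(C)P(=O)(OCC)OCC)C1 | intermediate
23 | S,S-dioxide of 22 (cyclic α-chlorosulfone) | CC1S(=O)(=O)C(Cl)CC/C(CO[Si](C)(C)C(C)(C)C)=C/[C@H]2OC(=O)[C@@H](C)[C@@H]2[C@@H](OC(=O)C(C)P(=O)(OCC)OCC)C1 | intermediate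
24 | glycolaldehyde dimer (1,4-dioxane-2,5-diol) | OC1COC(O)CO1 | starting material
25 | 1,10-episulfone (thiirane S,S-dioxide spanning C1 and C10, cis-fused to the ten-membered ring) | CC12S(=O)(=O)C1CC/C(CO[Si](C)(C)C(C)(C)C)=C/[C@H]3OC(=O)[C@@H](C)[C@@H]3[C@@H](OC(=O)C(C)P(=O)(OCC)OCC)C2 | intermediate
26 | (3S,3aR,4S,6Z,10Z,11aR)-10-({[tert-butyl(dimethyl)silyl]oxy}methyl)-3,6-dimethyl-2-oxo-2,3,3a,4,5,8,9,11a-octahydrocyclodeca[b]furan-4-yl 2-(diethoxyphosphoryl)propanoate (present as its potassium carbanion) | C/C1=C/CC/C(CO[Si](C)(C)C(C)(C)C)=C/[C@H]2OC(=O)[C@@H](C)[C@@H]2[C@@H](OC(=O)C(C)P(=O)(OCC)OCC)C1 | intermediate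
27 | (3S,3aR,4S,6Z,10Z,11aR)-10-({[tert-butyl(dimethyl)silyl]oxy}methyl)-3,6-dimethyl-2-oxo-2,3,3a,4,5,8,9,11a-octahydrocyclodeca[b]furan-4-yl (2E)-4-hydroxy-2-methylbut-2-enoate | C/C1=C/CC/C(CO[Si](C)(C)C(C)(C)C)=C/[C@H]2OC(=O)[C@@H](C)[C@@H]2[C@@H](OC(=O)/C(C)=C/CO)C1 | intermediate
28 | (3S,3aR,4S,6Z,10Z,11aR)-10-(hydroxymethyl)-3,6-dimethyl-2-oxo-2,3,3a,4,5,8,9,11a-octahydrocyclodeca[b]furan-4-yl (2E)-4-hydroxy-2-methylbut-2-enoate | C/C1=C/CC/C(CO)=C/[C@H]2OC(=O)[C@@H](C)[C@@H]2[C@@H](OC(=O)/C(C)=C/CO)C1 | target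

**Totals**
Total steps: 12. Longest linear sequence: 11 (steps 1–3, then 5–12; step 4 is the one‑step side branch).

**The three steps most likely to fail**

Step 11 (new tandem polyanion Ramberg–Bäcklund/HWE). Risks are incompatibility of the phosphonoacetate or lactone with the ring contraction, Z/E leakage, and aldol side reactions of the enolate with glycolaldehyde. The fallback uses only known chemistry and moves the ring contraction ahead of the side chain. It sets out from 18 and comes back at 27. Alcohol 18 is silylated (TESOTf, 2,6‑lutidine) to the C8 triethylsilyl ether F1. Hydrazinolysis gives the thiol F2, and Cs2CO3/NaI high‑dilution S‑alkylation closes the thiacycle F3. NCS gives the α‑chloro sulfide F4 and mCPBA the α‑chlorosulfone F5. A classical KOt‑Bu Ramberg–Bäcklund reaction (via the episulfone F6) gives the ring‑contracted (Z,E)‑diene TES ether F7. PPTS/MeOH removes the secondary TES group selectively to give the 8‑hydroxy lactone F8. Steglich esterification with 2‑(diethoxyphosphoryl)propanoic acid then gives 26, now isolated, and a separate Masamune–Roush HWE (LiCl, DBU, MeCN, 24) gives 27.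

Step 9 (closure of the 11‑membered thiacycle by S‑alkylation). Risks are oligomerisation and slow displacement at the chloride. The fallback changes the ring‑closing event to a sulfide stitch at the ketone stage. It sets out from 16 and comes back at 21. Treating 16 with Na2S·9H2O (1 equiv), NaI and NaHCO3 in DMF–H2O at high dilution forms both C–S bonds (conjugate addition at C10, SN2 at C1) to give the thiacyclic ketone F9. (R)‑CBS reduction gives the 8S alcohol F10, and Steglich esterification with the phosphonoacid gives 21.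

Step 7 (reagent‑controlled reduction at C8 next to the C7 stereocentre). The risk is that substrate bias overrides the catalyst. The fallback uses the wrong epimer productively. It sets out from 17 and comes back at 19. NaBH4/CeCl3 (MeOH, −78 °C) or whichever reductant gives mainly the 8R alcohol F11 is used, and Mitsunobu esterification (PPh3, DIAD, 2‑(diethoxyphosphoryl)propanoic acid) installs the phosphonoester with inversion to give 19.

**Further compounds**
F1 | step 11 | C8 triethylsilyl ether of 18 | ClCCC/C(CO[Si](C)(C)C(C)(C)C)=C/[C@H]1OC(=O)[C@@H](C)[C@@H]1[C@@H](O[Si](CC)(CC)CC)CC(C)SC(C)=O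
F2 | step 11 | thiol from F1 | ClCCC/C(CO[Si](C)(C)C(C)(C)C)=C/[C@H]1OC(=O)[C@@H](C)[C@@H]1[C@@H](O[Si](CC)(CC)CC)CC(C)S
F3 | step 11 | 11-membered thiacycle with 8-O-TES | CC1SCCC/C(CO[Si](C)(C)C(C)(C)C)=C/[C@H]2OC(=O)[C@@H](C)[C@@H]2[C@@H](O[Si](CC)(CC)CC)C1
F4 | step 11 | α-chloro sulfide of F3 | CC1SC(Cl)CC/C(CO[Si](C)(C)C(C)(C)C)=C/[C@H]2OC(=O)[C@@H](C)[C@@H]2[C@@H](O[Si](CC)(CC)CC)C1
F5 | step 11 | α-chlorosulfone of F3 | CC1S(=O)(=O)C(Cl)CC/C(CO[Si](C)(C)C(C)(C)C)=C/[C@H]2OC(=O)[C@@H](C)[C@@H]2[C@@H](O[Si](CC)(CC)CC)C1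
F6 | step 11 | 1,10-episulfone with 8-O-TES | CC12S(=O)(=O)C1CC/C(CO[Si](C)(C)C(C)(C)C)=C/[C@H]3OC(=O)[C@@H](C)[C@@H]3[C@@H](O[Si](CC)(CC)CC)C2
F7 | step 11 | ring-contracted (1(10)Z,4-ring-trans) diene lactone with 8-O-TES and 15-O-TBS | C/C1=C/CC/C(CO[Si](C)(C)C(C)(C)C)=C/[C@H]2OC(=O)[C@@H](C)[C@@H]2[C@@H](O[Si](CC)(CC)CC)C1
F8 | step 11 | (3S,3aR,4S,6Z,10Z,11aR)-10-({[tert-butyl(dimethyl)silyl]oxy}methyl)-4-hydroxy-3,6-dimethyl-3a,4,5,8,9,11a-hexahydrocyclodeca[b]furan-2(3H)-one | C/C1=C/CC/C(CO[Si](C)(C)C(C)(C)C)=C/[C@H]2OC(=O)[C@@H](C)[C@@H]2[C@@H](O)C1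
F9 | step 9 | 11-membered thiacyclic C8 ketone (S bridges C1 and C10) | CC1SCCC/C(CO[Si](C)(C)C(C)(C)C)=C/[C@H]2OC(=O)[C@@H](C)[C@@H]2C(=O)C1
F10 | step 9 | 8S alcohol of F9 | CC1SCCC/C(CO[Si](C)(C)C(C)(C)C)=C/[C@H]2OC(=O)[C@@H](C)[C@@H]2[C@@H](O)C1
F11 | step 7 | 8R epimer of 18 | ClCCC/C(CO[Si](C)(C)C(C)(C)C)=C/[C@H]1OC(=O)[C@@H](C)[C@@H]1[C@H](O)CC(C)SC(C)=O
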